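1.01 is the number to hold. It is the split: at the start of Monday's flask, the second step's constant times [fresh partner], over the first step's constant times [substrate]. Think of one tank with two drains, where the coupling partner is the tank and the split is the ratio of the two outflows.

all flasks: substrate 0.10 M; fresh partner 2.00 equiv; coupling partner 1.50 equiv; time 1.0 h

| charge | temperature |
|---|---|
| Monday's | 10 °C |
| Sunday's | 0 °C |

    substrate + coupling partner → open intermediate (k1 = 0.0020 L mol⁻¹ s⁻¹, Ea1 = 60.0 kJ mol⁻¹)
    coupling partner + fresh partner → second intermediate (k2 = 9.2 × 10⁻⁴ L mol⁻¹ s⁻¹, Ea2 = 66.0 kJ mol⁻¹)
    open intermediate + second intermediate → target (k3 = 0.0015 L mol⁻¹ s⁻¹, Ea3 = 47.0 kJ mol⁻¹)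
    second intermediate → side product (k4 = 5.6 × 10⁻⁴ s⁻¹, Ea4 = 85.0 kJ mol⁻¹)
    target ⇌ isomer of the product (K5 = 0.75, k5 = 6.5 × 10⁻⁵ s⁻¹, Ea5 = 81.0 kJ mol⁻¹, ΔH5 = 4.00 kJ mol⁻¹)
    (constants at 0 °C)

- at 0 °C the constants are as listed, elsewhere as the activation energies and enthalpies make them

- which of these there is most of at the end, counted by the substrate in it, Monday's (target / open intermediate / isomer of the product / substrate)
- which of these there is most of at the end, counted by the substrate in it, Sunday's (target / open intermediate / isomer of the product / substrate)
- how much there is at the end of the one of these that leads, in percent of the substrate charged: Monday's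
- how much there is at the end of the one of these that leads, in percent of the substrate charged: Sunday's

My reckoning: with the split held steady, a share 1/(1+split) of the partner reaches the substrate, so Monday's 1.50 equiv of partner converts about 0.746 equiv of substrate. That estimate lies past 0.5 equiv, roughly where open intermediate overtakes substrate, so I name open intermediate for Monday's, with the amount open. I stop short on Sunday's flask: by the second step alone, with the other concentrations as charged, its partner has a half-life of 1.0 h, about the length of the run, so the clock counts there and I name no leader.

The forecast gives open intermediate at 56.5% (53% to 59%) for Monday's and substrate at 52.8% (50% to 56%) for Sunday's. Its ground: “The coupling partner is shared by two competing reactions and runs low”.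

The simulation gives open intermediate at 56.7% for Monday's and substrate at 52.8% for Sunday's, so both leaders are right and both amounts lie in range.

Monday's coupling partner, the limiting reagent, ends at 9.5% of its charge, less than the substrate's 39%. Now carry the split along. It scales with [fresh partner]/[substrate], so by the end of Monday's flask it stands at 1.60, and the outflow has tilted away from the substrate.

One run shows Monday's leader changing. The neighbour like Monday's flask but with 0.380 equiv of coupling partner has the same starting split, which gives about 0.189 equiv of substrate converted, so substrate should lead. That flask ends with 82.2% substrate and 17.5% open intermediate, and substrate leads.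

(The numbers of this flask are made up; the flask was simulated.)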